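The 1,2-dioxolane is cut at the C4–C5 ring bond, between the ring methylene and the quaternary peroxy carbon that bears the C16 chain. Both C–O bonds and both stereocentres are set first in an acyclic dialkyl peroxide: the tertiary peroxy carbon C3 by invertive opening of a Sharpless epoxide, the secondary peroxy carbon C5–H in an (S)-alkyl hydroperoxide. A rhodium alkylidene generated at C4 then inserts into the tertiary C5–H bond next to O1; this closes the ring O1–O2–C3–C4–C5 and makes C5 quaternary with retention. The step exploits the 1,5-relation of C4 and C5–H across the O–O bridge. The triene is joined last by Suzuki coupling.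

Key step: step 10

Remark: ring atoms are numbered O1, O2, C3 (acetic acid arm), C4, C5 (long chain); the target is (3R,5S) with the two ring methyl groups trans, and acid-catalysed opening of the trisubstituted epoxide by a hydroperoxide is taken to occur at the tertiary carbon with inversion.

Step 1
Reactants: 1 but-3-yn-1-ol
Product: 2 tert-butyl(but-3-yn-1-yloxy)diphenylsilane
Conditions: t-BuPh2SiCl, imidazole, DMF, 0 °C → rt
Reagents that add atoms: tert-butyl(chloro)diphenylsilane CC(C)(C)[Si](Cl)(c1ccccc1)c1ccccc1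
Why: Imidazole-promoted silylation of the primary alcohol gives an ether that should survive the Lewis-acid, peroxide and carbene steps that follow; no stereocentre is involved.

Step 2
Reactants: 2 tert-butyl(but-3-yn-1-yloxy)diphenylsilane
Product: 5 (2E)-5-{[tert-butyl(diphenyl)silyl]oxy}-3-methylpent-2-en-1-ol, via alkenylalane 3 (not isolated), via lithium alanate 4 (not isolated)
Conditions: AlMe3, Cp2ZrCl2 (25 mol %), CH2Cl2, 0 °C → rt; n-BuLi, THF, −78 °C; (CH2O)n, −78 °C → rt; 1 M HCl
Reagents that add atoms: trimethylaluminium C[Al](C)C; formaldehyde (as paraformaldehyde) C=O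
Why: Negishi zirconium-catalysed carboalumination adds methyl and aluminium syn across the terminal alkyne with methyl on the internal carbon, and hydroxymethylation of the derived alanate occurs with retention, which fixes the (E) geometry.

Step 3
Reactants: 5 (2E)-5-{[tert-butyl(diphenyl)silyl]oxy}-3-methylpent-2-en-1-ol
Product: 6 [(2R,3R)-3-(2-{[tert-butyl(diphenyl)silyl]oxy}ethyl)-3-methyloxiran-2-yl]methanol
Conditions: Ti(Oi-Pr)4 (10 mol %), D-(−)-diethyl tartrate (12 mol %), t-BuOOH, 4 Å MS, CH2Cl2, −20 °C
Reagents that add atoms: tert-butyl hydroperoxide CC(C)(C)OO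
Why: Sharpless–Katsuki asymmetric epoxidation of the (E)-trisubstituted allylic alcohol with the D-(−)-tartrate complex should deliver oxygen to the face that gives the (2R,3R)-epoxide, the source of the C3 configuration.

Step 4
Reactants: 7 9-bromonon-1-ene; 8 (R)-2-methyloxirane
Product: 10 (2R)-dodec-11-en-2-ol, via Grignard reagent 9 (not isolated)
Conditions: Mg, THF, rt; CuI (10 mol %), 8, −30 → 0 °C; aq. NH4Cl
Reagents that add atoms: none
Why: Copper-catalysed opening of the epoxide by the primary Grignard reagent at the unsubstituted carbon leaves the stereocentre of (R)-propylene oxide untouched.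

Step 5
Reactants: 10 (2R)-dodec-11-en-2-ol
Product: 11 (2R)-dodec-11-en-2-yl methanesulfonate
Conditions: MsCl, Et3N, CH2Cl2, 0 °C
Reagents that add atoms: methanesulfonyl chloride CS(=O)(=O)Cl
Why: Sulfonylation at oxygen activates the secondary alcohol with retention at carbon.

Step 6
Reactants: 11 (2R)-dodec-11-en-2-yl methanesulfonate
Product: 12 (2S)-dodec-11-en-2-yl hydroperoxide
Conditions: H2O2 (50 % aq., large excess), KOH, MeOH, 0 °C → rt
Reagents that add atoms: hydrogen peroxide OO
Why: SN2 displacement of the secondary mesylate by hydroperoxide anion proceeds with inversion to the (S)-hydroperoxide, the excess of hydrogen peroxide suppresses a second alkylation, and the isolated terminal alkene is inert to alkaline peroxide.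

Step 7
Reactants: 6 [(2R,3R)-3-(2-{[tert-butyl(diphenyl)silyl]oxy}ethyl)-3-methyloxiran-2-yl]methanol; 12 (2S)-dodec-11-en-2-yl hydroperoxide
Product: 13 (2R,3S)-5-{[tert-butyl(diphenyl)silyl]oxy}-3-{[(2S)-dodec-11-en-2-yl]peroxy}-3-methylpentane-1,2-diol
Conditions: 12 (1.5 equiv), H3PMo12O40 (5 mol %), Et2O, 0 °C → rt
Reagents that add atoms: none
Why: Acid-catalysed epoxide opening by the hydroperoxide oxygen should occur at the tertiary carbon with backside attack, so C3 is inverted to (S) while the carbinol carbon of 12 is untouched, and the two fragments are joined without base, which a beta-hydroxy peroxide would not tolerate.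

Step 8
Reactants: 13 (2R,3S)-5-{[tert-butyl(diphenyl)silyl]oxy}-3-{[(2S)-dodec-11-en-2-yl]peroxy}-3-methylpentane-1,2-diol
Product: 14 (2S)-4-{[tert-butyl(diphenyl)silyl]oxy}-2-{[(2S)-dodec-11-en-2-yl]peroxy}-2-methylbutanal
Conditions: NaIO4, THF/H2O (pH 7), 0 °C → rt
Reagents that add atoms: none
Why: Malaprade glycol cleavage turns the 1,2-diol into the alpha-peroxy aldehyde, which cannot enolise or eliminate because its alpha-carbon is quaternary; neither stereocentre is touched.

Step 9
Reactants: 14 (2S)-4-{[tert-butyl(diphenyl)silyl]oxy}-2-{[(2S)-dodec-11-en-2-yl]peroxy}-2-methylbutanal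
Product: 15 N'-[(1E,2S)-4-{[tert-butyl(diphenyl)silyl]oxy}-2-{[(2S)-dodec-11-en-2-yl]peroxy}-2-methylbutylidene]-2,4,6-tri(propan-2-yl)benzenesulfonohydrazide
Conditions: 2,4,6-(i-Pr)3C6H2SO2NHNH2, THF, 0 °C → rt
Reagents that add atoms: 2,4,6-tri(propan-2-yl)benzenesulfonohydrazide CC(C)c1cc(C(C)C)c(S(=O)(=O)NN)c(C(C)C)c1
Why: Condensation of the aldehyde with the sulfonyl hydrazide gives the hydrazone, and the triisopropylbenzenesulfonyl group is chosen because its salts release a diazo compound near room temperature.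

Step 10
Reactants: 15 N'-[(1E,2S)-4-{[tert-butyl(diphenyl)silyl]oxy}-2-{[(2S)-dodec-11-en-2-yl]peroxy}-2-methylbutylidene]-2,4,6-tri(propan-2-yl)benzenesulfonohydrazide
Product: 17 tert-butyl{2-[(3S,5S)-5-(dec-9-en-1-yl)-3,5-dimethyl-1,2-dioxolan-3-yl]ethoxy}diphenylsilane, via diazoalkane 16 (not isolated)
Conditions: Cs2CO3, Rh2(OAc)4 (2 mol %), PhCF3 (high dilution), 40 °C
Reagents that add atoms: none
Why: Proposed new method: caesium carbonate converts the hydrazone into diazoalkane 16 by loss of sulfinate (Bamford–Stevens), dirhodium tetraacetate takes up the diazo carbon with loss of N2, and the electrophilic rhodium alkylidene at C4 inserts in a concerted three-centre step into the tertiary C5–H bond next to O1, so that the C4–C5 bond and the ring form together. The closest known reaction type is the metal-catalysed intramolecular 1,5-C–H insertion of alkyl carbenes, generated from N-sulfonylhydrazones, into C–H bonds alpha to an ether oxygen (giving tetrahydrofurans), together with dirhodium carbenoid insertion into tertiary C–H bonds. The 1,2-dioxolane is closed in the 1,5-insertion mode, the carbenoid carbon bonding to the fifth atom of the chain C4–C3–O2–O1–C5. C5 becomes quaternary with retention, because the new C–C bond takes the place of the C–H bond on the same face, so the (S) centre made by SN2 chemistry is carried over unchanged, while C3 is a spectator and no new stereocentre has to be selected. The step needs chemoselectivity for this insertion over 1,2-shift, ylide formation, cyclopropanation and azine formation: C3 is quaternary (no 1,2-hydride shift), the only heteroatom-activated C–H bond at 1,5-distance is the tertiary alpha-peroxy one, attack on O2 or O1 would need a three- or four-membered ylide, the ether oxygen is shielded by the bulky silyl group, and slow diazo release at high dilution disfavours bimolecular paths.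

Step 11
Reactants: 17 tert-butyl{2-[(3S,5S)-5-(dec-9-en-1-yl)-3,5-dimethyl-1,2-dioxolan-3-yl]ethoxy}diphenylsilane
Product: 18 2-[(3S,5S)-5-(dec-9-en-1-yl)-3,5-dimethyl-1,2-dioxolan-3-yl]ethan-1-ol
Conditions: Bu4NF, AcOH, THF, 0 °C → rt
Reagents that add atoms: none
Why: Buffered fluoride cleaves the Si–O bond, and the tetrasubstituted dialkyl peroxide has no acidic or electrophilic site that fluoride could attack.

Step 12
Reactants: 18 2-[(3S,5S)-5-(dec-9-en-1-yl)-3,5-dimethyl-1,2-dioxolan-3-yl]ethan-1-ol
Product: 19 2-[(3R,5S)-5-(dec-9-en-1-yl)-3,5-dimethyl-1,2-dioxolan-3-yl]acetic acid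
Conditions: TEMPO (20 mol %), PhI(OAc)2, MeCN/H2O, rt
Reagents that add atoms: water O
Why: Oxoammonium (TEMPO) oxidation takes the primary alcohol through the aldehyde hydrate to the acid without touching the peroxide or the terminal alkene; the descriptor at C3 changes only because the priorities change.

Step 13
Reactants: 19 2-[(3R,5S)-5-(dec-9-en-1-yl)-3,5-dimethyl-1,2-dioxolan-3-yl]acetic acid
Product: 20 2-[(3R,5S)-3,5-dimethyl-5-[(9E)-10-(4,4,5,5-tetramethyl-1,3,2-dioxaborolan-2-yl)dec-9-en-1-yl]-1,2-dioxolan-3-yl]acetic acid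
Conditions: vinylboronic acid pinacol ester (3 equiv), second-generation Grubbs catalyst RuCl2(PCy3)(H2IMes)(=CHPh) (5 mol %), CH2Cl2, 40 °C
Reagents that add atoms: 4,4,5,5-tetramethyl-2-vinyl-1,3,2-dioxaborolane C=CB1OC(C)(C)C(C)(C)O1
Why: Olefin cross-metathesis of the terminal alkene with the slowly dimerising vinylboronate should give the (E)-alkenylboronate under thermodynamic control, and ruthenium alkylidenes tolerate dialkyl peroxides and free acids.

Step 14
Reactants: 21 (2E)-pent-2-enal
Product: 22 (1E,3E)-1-iodohexa-1,3-diene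
Conditions: CHI3, CrCl2, THF, 0 °C, dark
Reagents that add atoms: iodoform IC(I)I
Why: Takai iodo-olefination of the enal should give the (E)-iodoalkene through anti elimination from the gem-dichromium adduct, with the existing (E) double bond unchanged.

Step 15
Reactants: 20 2-[(3R,5S)-3,5-dimethyl-5-[(9E)-10-(4,4,5,5-tetramethyl-1,3,2-dioxaborolan-2-yl)dec-9-en-1-yl]-1,2-dioxolan-3-yl]acetic acid; 22 (1E,3E)-1-iodohexa-1,3-diene
Product: 23 2-[(3R,5S)-5-[(9E,11E,13E)-hexadeca-9,11,13-trien-1-yl]-3,5-dimethyl-1,2-dioxolan-3-yl]acetic acid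
Conditions: Pd(PPh3)4 (5 mol %), K3PO4 (aq.), THF, rt, degassed, dark; dilute acid work-up
Reagents that add atoms: none
Why: Suzuki–Miyaura coupling joins the two sp2 carbons with retention of both double-bond geometries to give the (9E,11E,13E)-triene, and mild aqueous base at room temperature leaves the dioxolane and the carboxylate intact.

Compound list
1 | but-3-yn-1-ol | C#CCCO | starting material
2 | tert-butyl(but-3-yn-1-yloxy)diphenylsilane | C#CCCO[Si](c1ccccc1)(c1ccccc1)C(C)(C)C | intermediate
3 | [(1E)-4-{[tert-butyl(diphenyl)silyl]oxy}-2-methylbut-1-en-1-yl]dimethylalumane | C[Al](C)/C=C(\C)CCO[Si](c1ccccc1)(c1ccccc1)C(C)(C)C | intermediate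
4 | lithium butyl[(1E)-4-{[tert-butyl(diphenyl)silyl]oxy}-2-methylbut-1-en-1-yl]dimethylaluminate | [Li+].CCCC[Al-](C)(C)/C=C(\C)CCO[Si](c1ccccc1)(c1ccccc1)C(C)(C)C | intermediate
5 | (2E)-5-{[tert-butyl(diphenyl)silyl]oxy}-3-methylpent-2-en-1-ol | OC/C=C(\C)CCO[Si](c1ccccc1)(c1ccccc1)C(C)(C)C | intermediate
6 | [(2R,3R)-3-(2-{[tert-butyl(diphenyl)silyl]oxy}ethyl)-3-methyloxiran-2-yl]methanol | OC[C@H]1O[C@]1(C)CCO[Si](c1ccccc1)(c1ccccc1)C(C)(C)C | intermediate
7 | 9-bromonon-1-ene | C=CCCCCCCCBr | starting material
8 | (R)-2-methyloxirane | C[C@@H]1CO1 | starting material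
9 | non-8-en-1-ylmagnesium bromide | C=CCCCCCCC[Mg]Br | intermediate
10 | (2R)-dodec-11-en-2-ol | C[C@@H](O)CCCCCCCCC=C | intermediate
11 | (2R)-dodec-11-en-2-yl methanesulfonate | C[C@@H](OS(C)(=O)=O)CCCCCCCCC=C | intermediate
12 | (2S)-dodec-11-en-2-yl hydroperoxide | C[C@H](OO)CCCCCCCCC=C | intermediate
13 | (2R,3S)-5-{[tert-butyl(diphenyl)silyl]oxy}-3-{[(2S)-dodec-11-en-2-yl]peroxy}-3-methylpentane-1,2-diol | OC[C@@H](O)[C@@](C)(OO[C@@H](C)CCCCCCCCC=C)CCO[Si](c1ccccc1)(c1ccccc1)C(C)(C)C | intermediate
14 | (2S)-4-{[tert-butyl(diphenyl)silyl]oxy}-2-{[(2S)-dodec-11-en-2-yl]peroxy}-2-methylbutanal | O=C[C@@](C)(OO[C@@H](C)CCCCCCCCC=C)CCO[Si](c1ccccc1)(c1ccccc1)C(C)(C)C | intermediate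
15 | N'-[(1E,2S)-4-{[tert-butyl(diphenyl)silyl]oxy}-2-{[(2S)-dodec-11-en-2-yl]peroxy}-2-methylbutylidene]-2,4,6-tri(propan-2-yl)benzenesulfonohydrazide | CC(C)c1cc(C(C)C)c(S(=O)(=O)N/N=C/[C@@](C)(OO[C@@H](C)CCCCCCCCC=C)CCO[Si](c2ccccc2)(c2ccccc2)C(C)(C)C)c(C(C)C)c1 | intermediate
16 | tert-butyl{[(3S)-4-diazo-3-{[(2S)-dodec-11-en-2-yl]peroxy}-3-methylbutyl]oxy}diphenylsilane | [N-]=[N+]=C[C@@](C)(OO[C@@H](C)CCCCCCCCC=C)CCO[Si](c1ccccc1)(c1ccccc1)C(C)(C)C | intermediate
17 | tert-butyl{2-[(3S,5S)-5-(dec-9-en-1-yl)-3,5-dimethyl-1,2-dioxolan-3-yl]ethoxy}diphenylsilane | C=CCCCCCCCC[C@@]1(C)C[C@](C)(CCO[Si](c2ccccc2)(c2ccccc2)C(C)(C)C)OO1 | intermediate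
18 | 2-[(3S,5S)-5-(dec-9-en-1-yl)-3,5-dimethyl-1,2-dioxolan-3-yl]ethan-1-ol | C=CCCCCCCCC[C@@]1(C)C[C@](C)(CCO)OO1 | intermediate
19 | 2-[(3R,5S)-5-(dec-9-en-1-yl)-3,5-dimethyl-1,2-dioxolan-3-yl]acetic acid | C=CCCCCCCCC[C@@]1(C)C[C@](C)(CC(=O)O)OO1 | intermediate
20 | 2-[(3R,5S)-3,5-dimethyl-5-[(9E)-10-(4,4,5,5-tetramethyl-1,3,2-dioxaborolan-2-yl)dec-9-en-1-yl]-1,2-dioxolan-3-yl]acetic acid | CC1(C)OB(/C=C/CCCCCCCC[C@@]2(C)C[C@](C)(CC(=O)O)OO2)OC1(C)C | intermediate
21 | (2E)-pent-2-enal | CC/C=C/C=O | starting material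
22 | (1E,3E)-1-iodohexa-1,3-diene | CC/C=C/C=C/I | intermediate
23 | 2-[(3R,5S)-5-[(9E,11E,13E)-hexadeca-9,11,13-trien-1-yl]-3,5-dimethyl-1,2-dioxolan-3-yl]acetic acid | CC/C=C/C=C/C=C/CCCCCCCC[C@@]1(C)C[C@](C)(CC(=O)O)OO1 | target

Total step count: 15. Longest linear sequence: 11 steps (steps 1, 2, 3, 7, 8, 9, 10, 11, 12, 13, 15).

Steps most likely to fail

Step 10 (proposed new method). The rhodium alkylidene may be diverted before it reaches the C5–H bond: migration of a C3 substituent to the carbene carbon, attack of the carbenoid or of the nucleophilic diazo carbon on the O–O bond, azine formation, or base-induced loss of the peroxide at C5–H during diazo generation. The fallback uses the known peroxycarbenium–alkene annulation, which still forms the C4–C5 bond but gives up the stereospecific relay. It sets out from 10, which is oxidised (Dess–Martin periodinane) to dodec-11-en-2-one F1. F1 is converted with HC(OMe)3, MeOH and TsOH into 11,11-dimethoxydodec-1-ene F2. One methoxy group of F2 is exchanged with ethereal H2O2 and a trace of acid to give 11-hydroperoxy-11-methoxydodec-1-ene F3, which is silylated (Et3SiCl, imidazole) to triethyl[(2-methoxydodec-11-en-2-yl)peroxy]silane F4. The alkene partner tert-butyl[(3-methylbut-3-en-1-yl)oxy]diphenylsilane F5 is made from commercial 3-methylbut-3-en-1-ol and t-BuPh2SiCl. With SnCl4 in CH2Cl2 at −78 °C, F4 should ionise to the peroxycarbenium ion, the 1,1-disubstituted alkene of F5 should attack it through its CH2 terminus, and the silyl peroxide oxygen should capture the tertiary cation. This gives the constitution of 17 as a mixture of stereoisomers. Compound 17 would have to be separated from its diastereomer by chromatography and from its enantiomer by preparative HPLC on a chiral stationary phase; the route is rejoined at 17.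

Step 7. The opening may be slow or unselective: attack at C2, ionisation to a free tertiary cation with loss of configuration at C3, hydride shift to a carbonyl compound (Meinwald rearrangement), or acid-induced decomposition of the secondary hydroperoxide. The fallback reverses the roles of the partners. It sets out from 6, which is opened with a large excess of ethereal H2O2 (H3PMo12O40 cat.) at the tertiary carbon to give (2R,3S)-5-{[tert-butyl(diphenyl)silyl]oxy}-3-hydroperoxy-3-methylpentane-1,2-diol F6. The hydroperoxide group of F6, more acidic than the hydroxyl groups, is then alkylated with mesylate 11 (CsOH·H2O, DMF, 0 °C) with inversion at the carbinol carbon. The route is rejoined at 13.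

Step 15. Zerovalent palladium and phosphine may reduce the O–O bond, the alkenylboronate may protodeboronate, or the triene may isomerise under the coupling conditions. The fallback builds the C9–C10 double bond by Horner–Wadsworth–Emmons olefination instead. It sets out from 19, which is ozonised (O3, CH2Cl2, −78 °C; Me2S) to 2-[(3R,5S)-3,5-dimethyl-5-(9-oxononyl)-1,2-dioxolan-3-yl]acetic acid F7. Commercial (2E,4E)-hepta-2,4-dienal is reduced (NaBH4, CeCl3·7H2O, MeOH) to (2E,4E)-hepta-2,4-dien-1-ol F8 and converted with PBr3 into (2E,4E)-1-bromohepta-2,4-diene F9. Michaelis–Arbuzov reaction of F9 with P(OEt)3 gives diethyl [(2E,4E)-hepta-2,4-dien-1-yl]phosphonate F10. An excess of lithiated F10 (LiHMDS, THF/DMPU, −78 °C → 0 °C) should take up the acidic proton of F7 and olefinate the aldehyde with (E) selectivity. The route is rejoined at 23.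

Further compounds
F1 | step 10 | dodec-11-en-2-one | CC(=O)CCCCCCCCC=C
F2 | step 10 | 11,11-dimethoxydodec-1-ene | COC(C)(OC)CCCCCCCCC=C
F3 | step 10 | 11-hydroperoxy-11-methoxydodec-1-ene | COC(C)(OO)CCCCCCCCC=C
F4 | step 10 | triethyl[(2-methoxydodec-11-en-2-yl)peroxy]silane | COC(C)(OO[Si](CC)(CC)CC)CCCCCCCCC=C
F5 | step 10 | tert-butyl[(3-methylbut-3-en-1-yl)oxy]diphenylsilane | C=C(C)CCO[Si](c1ccccc1)(c1ccccc1)C(C)(C)C
F6 | step 7 | (2R,3S)-5-{[tert-butyl(diphenyl)silyl]oxy}-3-hydroperoxy-3-methylpentane-1,2-diol | OC[C@@H](O)[C@@](C)(OO)CCO[Si](c1ccccc1)(c1ccccc1)C(C)(C)C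
F7 | step 15 | 2-[(3R,5S)-3,5-dimethyl-5-(9-oxononyl)-1,2-dioxolan-3-yl]acetic acid | O=CCCCCCCCC[C@@]1(C)C[C@](C)(CC(=O)O)OO1
F8 | step 15 | (2E,4E)-hepta-2,4-dien-1-ol | CC/C=C/C=C/CO
F9 | step 15 | (2E,4E)-1-bromohepta-2,4-diene | CC/C=C/C=C/CBr
F10 | step 15 | diethyl [(2E,4E)-hepta-2,4-dien-1-yl]phosphonate | CC/C=C/C=C/CP(=O)(OCC)OCC
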